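**Assumption:** the target has no stereogenic centre (it is achiral), so "single enantiomer" is taken to mean the single geometric isomer drawn, with an (E)-enone and a (2E)-geranyl olefin.

## Retrosynthetic overview

1. No ring is formed: the A ring is bought as paeonol (1) and the C10 chain as geranyl bromide (2), which carries the (E)-trisubstituted olefin.
2. The aryl–geranyl bond (C3′–C1″) comes from O-geranylation of 1 with 2 to give ether 3, then a clay-promoted [1,3] O→C shift to ketone 4.
3. The enone Cα=Cβ bond is made last, by Claisen–Schmidt condensation of 4 with 4-hydroxybenzaldehyde (5) to give the target 6.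
4. Stereochemistry: the geranyl (E)-olefin is carried through from 2, and the enone (E)-olefin is set thermodynamically in the aldol dehydration.

## Route

**Step 1**
Reactants: 1, paeonol (1-(2-hydroxy-4-methoxyphenyl)ethan-1-one); 2, geranyl bromide ((2E)-1-bromo-3,7-dimethylocta-2,6-diene)
Product: 3, 1-{2-[(2E)-3,7-dimethylocta-2,6-dien-1-yl]oxy-4-methoxyphenyl}ethan-1-one (paeonol 2-O-geranyl ether)
Conditions: K2CO3 (2 equiv), 2 (1.2 equiv), DMF, rt → 50 °C, 12 h
Reagents that add atoms: geranyl bromide (2), BrC/C=C(\C)CCC=C(C)C
Why: Williamson ether synthesis; in a polar aprotic solvent the phenoxide attacks the primary allylic bromide by SN2 at oxygen, the only free OH, and the (E)-olefin is untouched.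

**Step 2**
Reactants: 3, paeonol 2-O-geranyl ether
Product: 4, 1-{3-[(2E)-3,7-dimethylocta-2,6-dien-1-yl]-2-hydroxy-4-methoxyphenyl}ethan-1-one (3′-geranylpaeonol)
Conditions: Montmorillonite K10 (oven-dried, about 1 g/mmol), CH2Cl2, 0 °C, 1–2 h; filter through Celite; chromatography
Reagents that add atoms: none
Why: acid-clay-promoted formal [1,3] O→C shift; the geranyl group moves as a tight ion pair to C3, the only free ortho carbon, which is activated by both the OH and the OMe. It arrives with its linear (E)-connectivity, unlike a thermal [3,3] Claisen, which would give the inverted linalyl-type substituent; re-forming the chelated phenol drives the reaction. Low temperature and short contact time limit C5 migration, chroman formation and loss of the geranyl group.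

**Step 3**
Reactants: 4, 3′-geranylpaeonol; 5, 4-hydroxybenzaldehyde
Product: 6, xanthoangelol F ((2E)-1-{3-[(2E)-3,7-dimethylocta-2,6-dien-1-yl]-2-hydroxy-4-methoxyphenyl}-3-(4-hydroxyphenyl)prop-2-en-1-one)
Conditions: 5 (1.5 equiv), 50% aq KOH (about 15 equiv), EtOH, rt, 48 h; then 1 M HCl to pH 4–5 at 0 °C
Reagents that add atoms: 4-hydroxybenzaldehyde (5), O=Cc1ccc(O)cc1
Why: Claisen–Schmidt condensation; the methyl ketone enolate adds to the non-enolisable aldehyde, and E1cB dehydration gives the conjugated (E)-enone under thermodynamic control. The geranyl chain is inert to base, and cold, mild acidification returns the free phenols without flavanone or chroman cyclisation.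

## Compound list

1 | Paeonol, 1-(2-hydroxy-4-methoxyphenyl)ethan-1-one | COc1ccc(C(C)=O)c(O)c1 | starting material
2 | Geranyl bromide, (2E)-1-bromo-3,7-dimethylocta-2,6-diene | BrC/C=C(\C)CCC=C(C)C | starting material
3 | 1-{2-[(2E)-3,7-Dimethylocta-2,6-dien-1-yl]oxy-4-methoxyphenyl}ethan-1-one | COc1ccc(C(C)=O)c(OC/C=C(\C)CCC=C(C)C)c1 | intermediate
4 | 1-{3-[(2E)-3,7-Dimethylocta-2,6-dien-1-yl]-2-hydroxy-4-methoxyphenyl}ethan-1-one | COc1ccc(C(C)=O)c(O)c1C/C=C(\C)CCC=C(C)C | intermediate
5 | 4-Hydroxybenzaldehyde | O=Cc1ccc(O)cc1 | starting material
6 | Xanthoangelol F | COc1ccc(C(=O)/C=C/c2ccc(O)cc2)c(O)c1C/C=C(\C)CCC=C(C)C | target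

## Summary

Total step count: 3
Longest linear sequence: 3 steps (1 → 3 → 4 → 6)

Steps most likely to fail, in order of risk:

1. **Step 2 (clay [1,3] shift).** Risks are migration to C5, cleavage back to paeonol, and acid-induced cyclisation or E/Z scrambling of the geranyl unit. Fallback: drop the O→C migration and make 4 by direct C3 geranylation of 2,4-dihydroxyacetophenone (geranyl bromide, aq KOH), then chelation-controlled selective 4-O-methylation (MeI, K2CO3, acetone). The first of these is low-yielding but gives the C3 isomer directly.
2. **Step 3 (condensation with the unprotected aldehyde).** Under KOH the aldehyde is a phenoxide and a poor electrophile, so conversion may be slow, and some flavanone may form on work-up. Fallback: switch to a protecting-group strategy, condensing 4 with 4-(tetrahydropyran-2-yloxy)benzaldehyde or 4-(methoxymethoxy)benzaldehyde and then removing the group with mild acid (PPTS, MeOH, 40 °C for THP). This adds one step.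
3. **Step 1 (O-geranylation of the chelated phenol).** Risks are sluggish O-alkylation and competing C- or SN2′-alkylation. Fallback: Mitsunobu etherification of 1 with geraniol (PPh3, DIAD, THF, 0 °C → rt), which avoids the allylic bromide altogether.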